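**Conventions.** Ring A is the guaiacyl ring, ring B the dihydropyran (O1, C2–C6), rings C and D the furan and benzene rings of the benzofuran (primed locants). TBS = tert-butyldimethylsilyl, TIPS = triisopropylsilyl, TBSO/TIPSO the corresponding silyloxy groups.

## The problem

Propolis-benzofuran A joins three ring systems by single bonds. Ring A sits on C2 of a 3,4-dihydro-2H-pyran (ring B), which carries an acetoxymethyl group on C3 and, on C5, the C2′ position of a 6-acetyl-5-hydroxybenzofuran (rings C and D). The only stereocentres are C2 and C3; they are adjacent, trans and (2R,3S). A synthesis therefore has to fix one of them absolutely and can let the other follow, since trans is both the kinetic result of a closed aldol transition state and the thermodynamic preference of a small ring. The C5=C6 alkene of ring B is an enol ether, conjugated to the benzofuran but still open to protonation at C5, so strong acid is excluded once it exists. C2 is a benzylic ether para to a phenolic oxygen and can ionize under acid; the primary acetate does not tolerate hydroxide and has to be placed on one alcohol in the presence of two phenols. The aryl methyl ketone is reducible and enolizable. The feature that opens the plan is the enol ether itself: C5 bears an aryl group and can be read as a former aryl ketone carbonyl, while C6 is bonded to O1, the oxygen of the C2 carbinol, and can be read as a former formate carbonyl. These two carbonyl carbons are 1,6-related through C4–C3–C2–O1, the spacing that a reductive carbonyl coupling closes to a six-membered ring.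

## Retrosynthesis

**Target 29 back to dihydropyran 26 (no skeletal bond cut).** The C3 acetate cannot be present when C5=C6 is made. Its carbonyl carbon is, like the formate carbon, five atoms from the ketone carbon (through C4, C3, CH2 and O) and would close a rival six-membered enol ether. The aryl methyl ketone would itself be coupled by titanium. So 29 is traced through acetate-ketal 28 and triol 27 to 26, in which both phenols and the primary alcohol are silyl ethers and the acetyl is a dioxolane. The forward steps need one fluoride treatment, an acylation that tells one primary alcohol from two phenols (a lipase), and a ketal hydrolysis gentle enough for the enol ether. By then the ketal is ortho to a free phenol and is the most acid-labile group in the molecule.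

**26 back to keto formate 25 (cut C5=C6).** This cut removes ring B and its only acid-sensitive function together and leaves two ordinary carbonyl groups. Cutting O1–C6 instead would demand an enolizable α-aryl aldehyde and a separate dehydration. Cutting C5–C2′ would demand a 5-metallated or 5-halogenated ring B, whose preparation is the same ring problem again. Cutting O1–C2 would put stereocentre formation into the ring closure. Precursor 25 is acyclic, with its two stereocentres in an aldol-type array. The forward reaction needs only chemoselectivity: intramolecular ketone–formate coupling in preference to dimerization or reduction.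

**25 back to hydroxy ketone 24, then to lactone 13 and benzofuran 21 (cut the formate C–O bond, then the C5–C2′ acyl–aryl bond).** The formate is an ester of the C2 hydroxyl of 24. Ketone 24 is the product of acyl substitution at lactone 13 by 2-lithiobenzofuran 22, made from 21. The lactone is both the acyl donor and the internal protecting group of the C2 hydroxyl, which is set free exactly when the formate is needed. A Friedel–Crafts acylation of the benzofuran would instead expose a benzylic ester to Lewis acid. The forward reaction must stop at mono-addition, which the tetrahedral lithium lactolate 23 should ensure at low temperature.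

**13 back to imide 6 and aldehyde 2 (cut C2–C3 and the lactone O–acyl bond).** Silyl ether 13 comes from alcohol 12, acid 11 and lactone imide 9 by functional-group changes only. Lactone imide 9 is the lactonized syn-aldol adduct of succinate imide 6 and aldehyde 2. This single C–C bond formation sets both stereocentres from one auxiliary, and the syn adduct maps onto the trans lactone. The precursors are small: 6 from oxazolidinone 3 and acid chloride 4, and 2 from vanillin 1. The (R)-auxiliary is required. The aryl silyl ether must survive LiOH/H2O2, which is why ring A carries TIPS and not TBS.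

**21 back to bromohydroquinone 14 (cut O1′–C2′, C3′–C3a′ and the acetyl C–C bond).** Ketal 21 comes from silyl ether 20 and hydroxybenzofuran 19. The furan ring of 19 is opened at O1′–C2′ to alkynylphenol 18, the desilylated form of 17. A Sonogashira cut of 17 gives bromide 15 and trimethylsilylacetylene 16, and 15 is the C-acetylation product of 14. Acylating before the furan exists avoids electrophilic chemistry on a benzofuran, which would go to C2′, C3′ or C4′. It also puts the acetyl group para to bromine, where halogen direction helps the acylation and the acyl group later activates the bromide for coupling. The forward acylation must enter para to bromine.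

## Roads not taken

**Alternative 1:** The furan ring would be made last, by cutting O1′–C2′ and C2′=C3′. Forward, ring B acid chloride A2 would acylate the phenol next to the phosphoniomethyl group of salt A3. Triethylamine would then form the ylide, which olefinates the new aryl ester carbonyl and gives silyl ether A1, one fluoride step from 29.
- Merits: intramolecular ester Wittig closure to benzofurans is mild and dependable. The acetyl and acetate groups travel unmasked because nothing in the sequence is reducing. The end game is one deprotection against three steps in the chosen plan.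
- Weak points: A2 already contains the whole of ring B with both stereocentres and the enol ether, now as a β-alkoxyacryloyl chloride, so the ring B problem is moved back and not solved. A3 offers two phenols and an enolizable acetyl group to an acid chloride and base; only the hydrogen bond of the second phenol to the acetyl favours the wanted O-acylation.
- Comparison: this road is better in protecting-group economy and end-game length. The chosen plan sets against that a key step that makes ring B itself, and a benzofuran that enters as a ready nucleophile in the step that releases the C2 hydroxyl.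

**Alternative 2:** Ring B would be assembled by cutting C2–C3 and O1–C6. Forward, silylated vanillin A6 and the 1-dimethylamino-3-silyloxy diene A5 would combine under a chiral diol hydrogen-bond donor. Acetyl chloride would expel dimethylamine and DBU would equilibrate C3, giving dihydropyranone A4.
- Merits: ring B and its stereochemistry arise in one catalytic asymmetric operation without an auxiliary. C3 is α to a ketone, so trans is under thermodynamic control.
- Weak points: A4 carries a carbonyl group at C4 that the target lacks. Removing the carbonyl oxygen of a vinylogous ester while keeping the C5=C6 enol ether is not a routine step; 1,2-reduction gives an allylic alcohol that ionizes with allylic transposition (Ferrier-type). A5 is substituted at both C2 and C4 of the diene, beyond the simple amino siloxy dienes for which hydrogen-bond catalysis is established. The acetyl group has to travel as a silyl enol ether.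
- Comparison: this road is superior in how absolute configuration is introduced. The chosen plan sets against that the correct oxidation level at C4 from the start, so no step is spent removing an oxygen that the ring-forming step put in.

**Alternative 3:** Ring B would be cut at O1–C2 and C3–C4. Forward, the 2-(benzofuran-2-yl)acrolein A8 would act as a 1-oxadiene towards the (E)-alkene of silylated coniferyl acetate A9 under a chiral imidodiphosphorimidate Brønsted acid. The product A7 is one fluoride step from 29.
- Merits: it is the shortest conceivable route. Both partners are achiral and small, the E geometry translates into trans, and the acetate and acetyl are already in place. If the cycloaddition works as drawn, it is shorter than the chosen plan by a wide margin.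
- Weak points: one step must deliver enantio-, diastereo- and chemoselectivity on a plain 2-aryl acrolein and a 1,2-disubstituted styrene. Bond formation is probably stepwise through a benzylic cation stabilized by the para silyloxy group, through which the trans relationship and the enantiomeric purity can leak and the allylic acetate of A9 can ionize. A8 is a reactive 2-substituted acrolein that can dimerize by self hetero-Diels–Alder reaction or polymerize. The acetyl and acetate carbonyls compete for the acid.
- Comparison: step count is conceded. The chosen plan sets against it stereocentres from an auxiliary aldol of predictable sense, and a single uncertain step that poses one chemoselectivity question.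

Key step: step 14

## Route

Assumption: hydroxy ketone 24 is taken to rest mainly in its open-chain form, because closure to the lactol would cost the conjugation between benzofuran and carbonyl; compounds 1, 3, 4, 14 and 16 are bought.

Step 1
Reactants: 1 vanillin (4-hydroxy-3-methoxybenzaldehyde)
Product: 2 3-methoxy-4-(triisopropylsilyloxy)benzaldehyde
Conditions: TIPSCl, imidazole, DMF, 0 °C → rt
Reagents that add atoms: chlorotriisopropylsilane (TIPSCl), CC(C)[Si](Cl)(C(C)C)C(C)C
Why: Routine phenol silylation; TIPS is chosen over TBS because this aryl ether must survive LiOH/H2O2 in step 4 and is still removed by fluoride at the end.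

Step 2
Reactants: 3 (R)-4-benzyl-1,3-oxazolidin-2-one; 4 methyl 4-chloro-4-oxobutanoate
Product: 6 methyl 4-[(4R)-4-benzyl-2-oxo-1,3-oxazolidin-3-yl]-4-oxobutanoate, via N-lithio oxazolidinone 5 (not isolated)
Conditions: n-BuLi, THF, −78 °C; then 4, −78 → 0 °C
Reagents that add atoms: none
Why: Standard N-acylation of a lithiated oxazolidinone by an acid chloride; the acid chloride reacts far faster than the methyl ester of the same molecule.

Step 3
Reactants: 6 methyl 4-[(4R)-4-benzyl-2-oxo-1,3-oxazolidin-3-yl]-4-oxobutanoate; 2 3-methoxy-4-(triisopropylsilyloxy)benzaldehyde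
Product: 9 (4R)-4-benzyl-3-{[(2R,3R)-2-[3-methoxy-4-(triisopropylsilyloxy)phenyl]-5-oxooxolan-3-yl]carbonyl}-1,3-oxazolidin-2-one (trans lactone), via Z-boron enolate 7 (not isolated), via boron aldolate 8 (not isolated)
Conditions: Bu2BOTf, i-Pr2NEt, CH2Cl2, 0 °C; then 2, −78 °C → rt; pH 7 buffer, H2O2, MeOH, 0 °C
Reagents that add atoms: none
Why: Evans syn-aldol reaction: Z-enolate 7 adds through a chair Zimmerman–Traxler transition state on the face away from the auxiliary benzyl group, which sets both centres (R at the imide-bearing carbon, R at the benzylic carbon). The aldolate oxygen of 8 then closes onto the γ-methyl ester (5-exo-trig), and the syn adduct corresponds to the trans lactone, which is also the more stable isomer; closure can be completed with a trace of acid on the crude if it lags.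

Step 4
Reactants: 9 the trans lactone imide
Product: 11 (2R,3R)-2-[3-methoxy-4-(triisopropylsilyloxy)phenyl]-5-oxooxolane-3-carboxylic acid, via peroxy acid 10 (not isolated)
Conditions: LiOH, H2O2, THF–H2O, 0 °C; Na2SO3; HCl to pH 2–3
Reagents that add atoms: hydrogen peroxide (acting as LiOOH), OO
Why: Hydroperoxide attacks the exocyclic imide carbonyl selectively and sulfite reduces peroxy acid 10 to the acid; any lactone opened by hydroxide re-closes on acidification because only the five-membered lactone can form. Auxiliary 3 is recovered and neither stereocentre is enolized under these cold conditions.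

Step 5
Reactants: 11 the lactone acid
Product: 12 (4S,5R)-4-(hydroxymethyl)-5-[3-methoxy-4-(triisopropylsilyloxy)phenyl]oxolan-2-one
Conditions: BH3·SMe2, THF, 0 °C → rt; MeOH quench
Reagents that add atoms: none
Why: Borane reduces a carboxylic acid through its acyloxyborane much faster than it touches a lactone. The medium is never basic, so the new primary alcohol does not translactonize; the descriptor at C4 changes to S only through the priority change.

Step 6
Reactants: 12 the hydroxymethyl lactone
Product: 13 (4S,5R)-4-[(tert-butyldimethylsilyloxy)methyl]-5-[3-methoxy-4-(triisopropylsilyloxy)phenyl]oxolan-2-one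
Conditions: TBSCl, imidazole, CH2Cl2, 0 °C → rt
Reagents that add atoms: tert-butylchlorodimethylsilane (TBSCl), CC(C)(C)[Si](C)(C)Cl
Why: Fast silylation of an unhindered primary alcohol; it blocks lactone migration and keeps any ester other than the formate away from the later ketyl.

Step 7
Reactants: 14 bromohydroquinone (2-bromobenzene-1,4-diol)
Product: 15 1-(4-bromo-2,5-dihydroxyphenyl)ethan-1-one
Conditions: AcOH, BF3·OEt2, 110 °C; then aq. NaOAc
Reagents that add atoms: acetic acid, CC(=O)O
Why: Friedel–Crafts-type C-acylation of a hydroquinone (O-acetate, then Fries-type shift). Of the three free positions, C3 is flanked by bromine and hydroxyl and C6 is meta to bromine, so the acyl group should enter C5, ortho to a hydroxyl and para to bromine.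

Step 8
Reactants: 15 1-(4-bromo-2,5-dihydroxyphenyl)ethan-1-one; 16 trimethylsilylacetylene
Product: 17 1-{2,5-dihydroxy-4-[(trimethylsilyl)ethynyl]phenyl}ethan-1-one
Conditions: PdCl2(PPh3)2 (cat.), CuI (cat.), Et3N, THF, 60 °C, under argon
Reagents that add atoms: none
Why: Sonogashira coupling; the bromide is para to the acetyl group and therefore activated for oxidative addition to zerovalent palladium. Partial ring closure at this stage would be harmless because step 9 completes it and removes silicon.

Step 9
Reactants: 17 the silylalkynyl hydroquinone ketone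
Product: 19 1-(5-hydroxy-1-benzofuran-6-yl)ethan-1-one, via terminal alkyne 18 (not isolated)
Conditions: TBAF, THF, 65 °C; aq. NH4Cl
Reagents that add atoms: none
Why: Fluoride removes the alkynyl silyl group, and the phenoxide ortho to the alkyne adds to it (5-endo-dig), helped by the acetyl group para to the alkyne. The second phenol is meta to the alkyne and cannot cyclize.

Step 10
Reactants: 19 1-(5-hydroxy-1-benzofuran-6-yl)ethan-1-one
Product: 20 1-[5-(tert-butyldimethylsilyloxy)-1-benzofuran-6-yl]ethan-1-one
Conditions: TBSCl, imidazole, DMF, 40 °C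
Reagents that add atoms: tert-butylchlorodimethylsilane (TBSCl), CC(C)(C)[Si](C)(C)Cl
Why: Silylation of a hydrogen-bonded ortho-acyl phenol needs mild warming but is routine; it removes the acidic proton before the lithiation.

Step 11
Reactants: 20 the silylated acetylbenzofuran
Product: 21 tert-butyldimethyl{[6-(2-methyl-1,3-dioxolan-2-yl)-1-benzofuran-5-yl]oxy}silane
Conditions: (TMSOCH2)2, TMSOTf (cat.), CH2Cl2, −78 → −20 °C; pyridine quench
Reagents that add atoms: 1,2-bis(trimethylsilyloxy)ethane, C[Si](C)(C)OCCO[Si](C)(C)C
Why: Noyori ketalization is aprotic and driven by formation of hexamethyldisiloxane, so it suits a hindered, electron-rich aryl ketone and leaves the aryl silyl ether alone. The dioxolane withstands organolithium, base and the reducing metal of step 14.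

Step 12
Reactants: 21 the ketal-protected benzofuran; 13 the silylated trans lactone
Product: 24 (3S,4R)-1-[5-TBSO-6-(2-methyl-1,3-dioxolan-2-yl)-1-benzofuran-2-yl]-3-[(TBSO)methyl]-4-hydroxy-4-[3-methoxy-4-(TIPSO)phenyl]butan-1-one, via 2-lithiobenzofuran 22 (not isolated), via lithium lactolate 23 (not isolated)
Conditions: n-BuLi, THF, −78 °C, 1 h; then 13, −78 °C; AcOH, −78 °C → rt
Reagents that add atoms: none
Why: C2′–H is the most acidic proton of a benzofuran, and 22 adds once to the lactone carbonyl. Lactolate 23 holds as a tetrahedral alkoxide at −78 °C, which prevents a second addition, and opens on protonation to the conjugated aryl ketone. Neither stereocentre is involved.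

Step 13
Reactants: 24 the hydroxy ketone
Product: 25 (1R,2S)-4-[5-TBSO-6-(2-methyl-1,3-dioxolan-2-yl)-1-benzofuran-2-yl]-2-[(TBSO)methyl]-1-[3-methoxy-4-(TIPSO)phenyl]-4-oxobutyl formate
Conditions: AcOCHO (preformed), pyridine, CH2Cl2, −20 → 0 °C
Reagents that add atoms: acetic formic anhydride, CC(=O)OC=O
Why: The mixed anhydride transfers its more electrophilic formyl group to the secondary alcohol. Pyridine keeps the medium basic, so the hydroxy ketone is not cyclodehydrated and the ketal is untouched; the C–O bond at C2 is not broken, so configuration is retained.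

Step 14
Reactants: 25 the keto formate
Product: 26 (2R,3S)-5-[5-TBSO-6-(2-methyl-1,3-dioxolan-2-yl)-1-benzofuran-2-yl]-3-[(TBSO)methyl]-2-[3-methoxy-4-(TIPSO)phenyl]-3,4-dihydro-2H-pyran
Conditions: TiCl3, Zn dust, DME, reflux, 2 h; then Et3N; 25 added by syringe pump over 20 h at reflux (final ca. 0.005 M); aq. K2CO3 work-up
Reagents that add atoms: none
Why: Low-valent titanium on the zinc surface transfers electrons to the conjugated benzofuranyl ketone, the more easily reduced carbonyl group, and gives a titanium-bound ketyl (or its doubly reduced equivalent) at C5. This carbon attacks the aldehyde-like formate carbonyl C6 held five atoms away, a 6-exo-trig closure that forms the C5–C6 bond and ring B in one event. The resulting titanium 1,2-diolate is deoxygenated on the oxophilic metal, as in every McMurry olefination, and leaves C5=C6 as the enol ether. The closest known reaction type is the intramolecular oxo-ester variant of the McMurry coupling, which turns keto esters into cyclic enol ethers and O-acyl ketones into furans and benzofurans; a formate is the most electrophilic member of the ester class. No stereocentre is created, and C2 and C3 are not at risk because neither is α to a carbonyl group (C3 is β to the ketone). The step needs chemoselectivity only: ring closure must outrun pinacol dimerization and simple ketone reduction, which slow addition at high dilution and the six-membered transition state should secure. No other carbonyl group is within reach of the ketyl, since the aryl methyl ketone is a dioxolane and every hydroxyl is a silyl ether. Triethylamine and the basic work-up protect the enol ether, the ketal and the benzylic C2–O bond from adventitious acid.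

Step 15
Reactants: 26 the fully protected dihydropyran
Product: 27 (2R,3S)-3-(hydroxymethyl)-2-(4-hydroxy-3-methoxyphenyl)-5-[5-hydroxy-6-(2-methyl-1,3-dioxolan-2-yl)-1-benzofuran-2-yl]-3,4-dihydro-2H-pyran
Conditions: TBAF, THF, 0 °C → rt; aq. NH4Cl
Reagents that add atoms: none
Why: Fluoride cleaves the two aryl silyl ethers quickly and the primary alkyl silyl ether at room temperature; the enol ether and the ketal are stable to these basic conditions. Should some ketal be lost on work-up, the material still converges on 29 after steps 16 and 17.

Step 16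
Reactants: 27 the triol ketal
Product: 28 {(2R,3S)-2-(4-hydroxy-3-methoxyphenyl)-5-[5-hydroxy-6-(2-methyl-1,3-dioxolan-2-yl)-1-benzofuran-2-yl]-3,4-dihydro-2H-pyran-3-yl}methyl acetate
Conditions: Novozym 435 (immobilized Candida antarctica lipase B), vinyl acetate, THF, 35 °C
Reagents that add atoms: vinyl acetate, CC(=O)OC=C
Why: Lipase-catalysed transesterification; the acyl-enzyme acylates primary aliphatic alcohols and leaves phenols untouched. Tautomerization of the vinyl alcohol leaving group to acetaldehyde makes the transfer irreversible, and the neutral medium spares the enol ether and ketal.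

Step 17
Reactants: 28 the acetate ketal
Product: 29 propolis-benzofuran A, [(2R,3S)-5-(6-acetyl-5-hydroxy-1-benzofuran-2-yl)-2-(4-hydroxy-3-methoxyphenyl)-3,4-dihydro-2H-pyran-3-yl]methyl acetate
Conditions: PPTS (cat.), acetone–H2O (20:1), rt
Reagents that add atoms: water, O
Why: Mild acid hydrolysis of a ketal; the dioxolane of an ortho-hydroxyaryl ketone ionizes readily because the phenol stabilizes and assists the oxocarbenium ion. The aryl-conjugated enol ether is protonated at C5 far more slowly and the acetate is inert, so the acetyl group should be freed selectively.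

## Compound list

1 | vanillin (4-hydroxy-3-methoxybenzaldehyde) | COc1cc(C=O)ccc1O | starting material
2 | 3-methoxy-4-(triisopropylsilyloxy)benzaldehyde | COc1cc(C=O)ccc1O[Si](C(C)C)(C(C)C)C(C)C | intermediate
3 | (R)-4-benzyl-1,3-oxazolidin-2-one | O=C1N[C@H](Cc2ccccc2)CO1 | starting material
4 | methyl 4-chloro-4-oxobutanoate | COC(=O)CCC(Cl)=O | starting material
5 | N-lithio derivative of (R)-4-benzyl-1,3-oxazolidin-2-one | [Li]N1[C@H](Cc2ccccc2)COC1=O | intermediate
6 | methyl 4-[(4R)-4-benzyl-2-oxo-1,3-oxazolidin-3-yl]-4-oxobutanoate | COC(=O)CCC(=O)N1[C@H](Cc2ccccc2)COC1=O | intermediate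
7 | Z-(O)-dibutylboron enolate of 6 | COC(=O)C/C=C(\OB(CCCC)CCCC)N1[C@H](Cc2ccccc2)COC1=O | intermediate
8 | dibutylboron aldolate of methyl (3R,4R)-3-{[(4R)-4-benzyl-2-oxo-1,3-oxazolidin-3-yl]carbonyl}-4-hydroxy-4-[3-methoxy-4-(triisopropylsilyloxy)phenyl]butanoate (syn adduct) | COC(=O)C[C@@H](C(=O)N1[C@H](Cc2ccccc2)COC1=O)[C@@H](OB(CCCC)CCCC)c1ccc(O[Si](C(C)C)(C(C)C)C(C)C)c(OC)c1 | intermediate
9 | (4R)-4-benzyl-3-{[(2R,3R)-2-[3-methoxy-4-(triisopropylsilyloxy)phenyl]-5-oxooxolan-3-yl]carbonyl}-1,3-oxazolidin-2-one | O=C1C[C@@H](C(=O)N2[C@H](Cc3ccccc3)COC2=O)[C@H](c2ccc(O[Si](C(C)C)(C(C)C)C(C)C)c(OC)c2)O1 | intermediate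
10 | (2R,3R)-2-[3-methoxy-4-(triisopropylsilyloxy)phenyl]-5-oxooxolane-3-carboperoxoic acid | O=C1C[C@@H](C(=O)OO)[C@H](c2ccc(O[Si](C(C)C)(C(C)C)C(C)C)c(OC)c2)O1 | intermediate
11 | (2R,3R)-2-[3-methoxy-4-(triisopropylsilyloxy)phenyl]-5-oxooxolane-3-carboxylic acid | O=C1C[C@@H](C(=O)O)[C@H](c2ccc(O[Si](C(C)C)(C(C)C)C(C)C)c(OC)c2)O1 | intermediate
12 | (4S,5R)-4-(hydroxymethyl)-5-[3-methoxy-4-(triisopropylsilyloxy)phenyl]oxolan-2-one | O=C1C[C@@H](CO)[C@H](c2ccc(O[Si](C(C)C)(C(C)C)C(C)C)c(OC)c2)O1 | intermediate
13 | (4S,5R)-4-[(tert-butyldimethylsilyloxy)methyl]-5-[3-methoxy-4-(triisopropylsilyloxy)phenyl]oxolan-2-one | O=C1C[C@@H](CO[Si](C)(C)C(C)(C)C)[C@H](c2ccc(O[Si](C(C)C)(C(C)C)C(C)C)c(OC)c2)O1 | intermediate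
14 | bromohydroquinone (2-bromobenzene-1,4-diol) | Oc1ccc(O)c(Br)c1 | starting material
15 | 1-(4-bromo-2,5-dihydroxyphenyl)ethan-1-one | CC(=O)c1cc(O)c(Br)cc1O | intermediate
16 | trimethylsilylacetylene | C#C[Si](C)(C)C | starting material
17 | 1-{2,5-dihydroxy-4-[(trimethylsilyl)ethynyl]phenyl}ethan-1-one | CC(=O)c1cc(O)c(C#C[Si](C)(C)C)cc1O | intermediate
18 | 1-(4-ethynyl-2,5-dihydroxyphenyl)ethan-1-one | CC(=O)c1cc(O)c(C#C)cc1O | intermediate
19 | 1-(5-hydroxy-1-benzofuran-6-yl)ethan-1-one | CC(=O)c1cc2occc2cc1O | intermediate
20 | 1-[5-(tert-butyldimethylsilyloxy)-1-benzofuran-6-yl]ethan-1-one | CC(=O)c1cc2occc2cc1O[Si](C)(C)C(C)(C)C | intermediate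
21 | tert-butyldimethyl{[6-(2-methyl-1,3-dioxolan-2-yl)-1-benzofuran-5-yl]oxy}silane | CC1(c2cc3occc3cc2O[Si](C)(C)C(C)(C)C)OCCO1 | intermediate
22 | 2-lithio derivative of 21 | [Li]c1cc2cc(O[Si](C)(C)C(C)(C)C)c(C3(C)OCCO3)cc2o1 | intermediate
23 | lithium (4S,5R)-2-[5-TBSO-6-(2-methyl-1,3-dioxolan-2-yl)-1-benzofuran-2-yl]-4-[(TBSO)methyl]-5-[3-methoxy-4-(TIPSO)phenyl]oxolan-2-olate (mixture at C2) | [Li]OC1(c2cc3cc(O[Si](C)(C)C(C)(C)C)c(C4(C)OCCO4)cc3o2)C[C@@H](CO[Si](C)(C)C(C)(C)C)[C@H](c2ccc(O[Si](C(C)C)(C(C)C)C(C)C)c(OC)c2)O1 | intermediate
24 | (3S,4R)-1-[5-TBSO-6-(2-methyl-1,3-dioxolan-2-yl)-1-benzofuran-2-yl]-3-[(TBSO)methyl]-4-hydroxy-4-[3-methoxy-4-(TIPSO)phenyl]butan-1-one | COc1cc([C@H](O)[C@@H](CC(=O)c2cc3cc(O[Si](C)(C)C(C)(C)C)c(C4(C)OCCO4)cc3o2)CO[Si](C)(C)C(C)(C)C)ccc1O[Si](C(C)C)(C(C)C)C(C)C | intermediate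
25 | (1R,2S)-4-[5-TBSO-6-(2-methyl-1,3-dioxolan-2-yl)-1-benzofuran-2-yl]-2-[(TBSO)methyl]-1-[3-methoxy-4-(TIPSO)phenyl]-4-oxobutyl formate | COc1cc([C@H](OC=O)[C@@H](CC(=O)c2cc3cc(O[Si](C)(C)C(C)(C)C)c(C4(C)OCCO4)cc3o2)CO[Si](C)(C)C(C)(C)C)ccc1O[Si](C(C)C)(C(C)C)C(C)C | intermediate
26 | (2R,3S)-5-[5-TBSO-6-(2-methyl-1,3-dioxolan-2-yl)-1-benzofuran-2-yl]-3-[(TBSO)methyl]-2-[3-methoxy-4-(TIPSO)phenyl]-3,4-dihydro-2H-pyran | COc1cc([C@@H]2OC=C(c3cc4cc(O[Si](C)(C)C(C)(C)C)c(C5(C)OCCO5)cc4o3)C[C@H]2CO[Si](C)(C)C(C)(C)C)ccc1O[Si](C(C)C)(C(C)C)C(C)C | intermediate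
27 | (2R,3S)-3-(hydroxymethyl)-2-(4-hydroxy-3-methoxyphenyl)-5-[5-hydroxy-6-(2-methyl-1,3-dioxolan-2-yl)-1-benzofuran-2-yl]-3,4-dihydro-2H-pyran | COc1cc([C@@H]2OC=C(c3cc4cc(O)c(C5(C)OCCO5)cc4o3)C[C@H]2CO)ccc1O | intermediate
28 | {(2R,3S)-2-(4-hydroxy-3-methoxyphenyl)-5-[5-hydroxy-6-(2-methyl-1,3-dioxolan-2-yl)-1-benzofuran-2-yl]-3,4-dihydro-2H-pyran-3-yl}methyl acetate | COc1cc([C@@H]2OC=C(c3cc4cc(O)c(C5(C)OCCO5)cc4o3)C[C@H]2COC(C)=O)ccc1O | intermediate
29 | propolis-benzofuran A, [(2R,3S)-5-(6-acetyl-5-hydroxy-1-benzofuran-2-yl)-2-(4-hydroxy-3-methoxyphenyl)-3,4-dihydro-2H-pyran-3-yl]methyl acetate | COc1cc([C@@H]2OC=C(c3cc4cc(O)c(C(C)=O)cc4o3)C[C@H]2COC(C)=O)ccc1O | target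

## Step count and risks

Total step count: 17. Longest linear sequence: 11 steps (steps 1, 3–6 and 12–17 from vanillin; the lines from 3 through steps 2–6 and 12–17, and from 14 through steps 7–17, are equally long).

**Step 14 (key step).** Three processes can divert it. Intermolecular pinacol coupling or plain reduction of the ketone may outrun ring closure. The formyl group may be lost, or the electron-rich benzylic C2–O bond ionized or reductively cleaved, at the Lewis-acidic reducing surface. The tetrahedral titanium hemiacetal may expel the C2 alkoxide and not be deoxygenated. Formates and non-aromatic six-membered products also lie at the edge of what the oxo-ester coupling has been used for.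

Fallback: abandon the reductive coupling and build C5=C6 by olefination. From hydroxy ketone 24, excess methoxymethylenetriphenylphosphorane (from (methoxymethyl)triphenylphosphonium chloride and KHMDS, THF, −78 → 0 °C) should give the methyl enol ether F1. Catalytic PPTS in CH2Cl2 should add the C2 hydroxyl to the protonated enol ether and give the cyclic methyl acetal F2. Warming F2 with catalytic PPTS in toluene over 5 Å sieves should expel methanol towards the conjugated enol ether, rejoining the route at 26.

**Step 7.** The acyl group may enter C6 (meta to bromine) instead of C5, or the O-acetate may shift incompletely. Halogen direction favours C5 but is not absolute on a free hydroquinone.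

Fallback: from 14, O-methylation (Me2SO4, K2CO3, acetone) gives 2-bromo-1,4-dimethoxybenzene F3. Friedel–Crafts acetylation of F3 (AcCl, AlCl3, CH2Cl2, 0 °C) goes para to bromine and gives 1-(4-bromo-2,5-dimethoxyphenyl)ethan-1-one F4. BBr3 (CH2Cl2, −78 °C → rt) removes both methyl groups, rejoining the route at 15.

**Step 12.** A second addition of 22 may occur if lactolate 23 opens before the quench, and the lactone may be enolized by the aryllithium.

Fallback: from lactone 13, MeNHOMe·HCl and AlMe3 (CH2Cl2, 0 °C) open the ring to the hydroxy Weinreb amide F5. Its hydroxyl is deprotonated with one equivalent of i-PrMgCl (THF, −40 °C), and 22 then adds once to the amide through the chelated tetrahedral intermediate, rejoining the route at 24 on work-up.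

**Step 16.** Acyl transfer to a primary alcohol next to two ring substituents may be slow in the enzyme pocket, and long reaction times invite phenol acetylation.

Fallback: from triol 27, Ac2O, pyridine and catalytic DMAP give the triacetate F6. Pyrrolidine (2.2 equiv, MeCN, 0 °C) cleaves the two aryl acetates by aminolysis and leaves the alkyl acetate, rejoining the route at 28.

**Step 17.** Hydration of the enol ether at C5/C6 or ionization at benzylic C2 may compete with ketal hydrolysis if the ketal proves less labile than expected.

Fallback: accept the hydration and undo it. From 28, aqueous acetic acid (AcOH–THF–H2O, 40 °C) hydrolyses the ketal and hydrates the enol ether to the keto lactol F7. Catalytic PPTS in toluene over 4 Å sieves (60 °C) dehydrates F7 to the conjugated enol ether, rejoining the route at 29.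

## Further compounds

F1 | step 14 | (1R,2S)-4-[5-TBSO-6-(2-methyl-1,3-dioxolan-2-yl)-1-benzofuran-2-yl]-2-[(TBSO)methyl]-5-methoxy-1-[3-methoxy-4-(TIPSO)phenyl]pent-4-en-1-ol (E/Z mixture) | COc1cc([C@H](O)[C@@H](CC(=COC)c2cc3cc(O[Si](C)(C)C(C)(C)C)c(C4(C)OCCO4)cc3o2)CO[Si](C)(C)C(C)(C)C)ccc1O[Si](C(C)C)(C(C)C)C(C)C
F2 | step 14 | (2R,3S)-5-[5-TBSO-6-(2-methyl-1,3-dioxolan-2-yl)-1-benzofuran-2-yl]-3-[(TBSO)methyl]-6-methoxy-2-[3-methoxy-4-(TIPSO)phenyl]oxane (mixture at C5 and C6) | COc1cc([C@@H]2OC(OC)C(c3cc4cc(O[Si](C)(C)C(C)(C)C)c(C5(C)OCCO5)cc4o3)C[C@H]2CO[Si](C)(C)C(C)(C)C)ccc1O[Si](C(C)C)(C(C)C)C(C)C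
F3 | step 7 | 2-bromo-1,4-dimethoxybenzene | COc1ccc(OC)c(Br)c1
F4 | step 7 | 1-(4-bromo-2,5-dimethoxyphenyl)ethan-1-one | CC(=O)c1cc(OC)c(Br)cc1OC
F5 | step 12 | (3S,4R)-3-[(tert-butyldimethylsilyloxy)methyl]-4-hydroxy-N-methoxy-N-methyl-4-[3-methoxy-4-(triisopropylsilyloxy)phenyl]butanamide | COc1cc([C@H](O)[C@@H](CC(=O)N(C)OC)CO[Si](C)(C)C(C)(C)C)ccc1O[Si](C(C)C)(C(C)C)C(C)C
F6 | step 16 | {(2R,3S)-2-(4-acetoxy-3-methoxyphenyl)-5-[5-acetoxy-6-(2-methyl-1,3-dioxolan-2-yl)-1-benzofuran-2-yl]-3,4-dihydro-2H-pyran-3-yl}methyl acetate | COc1cc([C@@H]2OC=C(c3cc4cc(OC(C)=O)c(C5(C)OCCO5)cc4o3)C[C@H]2COC(C)=O)ccc1OC(C)=O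
F7 | step 17 | [(2R,3S)-5-(6-acetyl-5-hydroxy-1-benzofuran-2-yl)-6-hydroxy-2-(4-hydroxy-3-methoxyphenyl)oxan-3-yl]methyl acetate (mixture at C5 and C6) | COc1cc([C@@H]2OC(O)C(c3cc4cc(O)c(C(C)=O)cc4o3)C[C@H]2COC(C)=O)ccc1O
A1 | alternative 1 | [(2R,3S)-5-(6-acetyl-5-hydroxy-1-benzofuran-2-yl)-2-[4-(tert-butyldimethylsilyloxy)-3-methoxyphenyl]-3,4-dihydro-2H-pyran-3-yl]methyl acetate | COc1cc([C@@H]2OC=C(c3cc4cc(O)c(C(C)=O)cc4o3)C[C@H]2COC(C)=O)ccc1O[Si](C)(C)C(C)(C)C
A2 | alternative 1 | (2R,3S)-3-(acetoxymethyl)-2-[4-(tert-butyldimethylsilyloxy)-3-methoxyphenyl]-3,4-dihydro-2H-pyran-5-carbonyl chloride | COc1cc([C@@H]2OC=C(C(Cl)=O)C[C@H]2COC(C)=O)ccc1O[Si](C)(C)C(C)(C)C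
A3 | alternative 1 | [(4-acetyl-2,5-dihydroxyphenyl)methyl]triphenylphosphonium bromide | CC(=O)c1cc(O)c(C[P+](c2ccccc2)(c2ccccc2)c2ccccc2)cc1O.[Br-]
A4 | alternative 2 | (2R,3S)-2-[4-TBSO-3-methoxyphenyl]-5-{5-TBSO-6-[1-(TBSO)vinyl]-1-benzofuran-2-yl}-3-[(TBSO)methyl]-2,3-dihydro-4H-pyran-4-one | COc1cc([C@@H]2OC=C(c3cc4cc(O[Si](C)(C)C(C)(C)C)c(C(=C)O[Si](C)(C)C(C)(C)C)cc4o3)C(=O)[C@H]2CO[Si](C)(C)C(C)(C)C)ccc1O[Si](C)(C)C(C)(C)C
A5 | alternative 2 | 2-{5-TBSO-6-[1-(TBSO)vinyl]-1-benzofuran-2-yl}-3,5-bis(TBSO)-N,N-dimethylpenta-1,3-dien-1-amine (alkene geometry not assigned) | CN(C)C=C(c1cc2cc(O[Si](C)(C)C(C)(C)C)c(C(=C)O[Si](C)(C)C(C)(C)C)cc2o1)C(O[Si](C)(C)C(C)(C)C)=CCO[Si](C)(C)C(C)(C)C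
A6 | alternative 2 | 4-(tert-butyldimethylsilyloxy)-3-methoxybenzaldehyde | COc1cc(C=O)ccc1O[Si](C)(C)C(C)(C)C
A7 | alternative 3 | [(2R,3S)-5-[6-acetyl-5-(tert-butyldimethylsilyloxy)-1-benzofuran-2-yl]-2-[4-(tert-butyldimethylsilyloxy)-3-methoxyphenyl]-3,4-dihydro-2H-pyran-3-yl]methyl acetate | COc1cc([C@@H]2OC=C(c3cc4cc(O[Si](C)(C)C(C)(C)C)c(C(C)=O)cc4o3)C[C@H]2COC(C)=O)ccc1O[Si](C)(C)C(C)(C)C
A8 | alternative 3 | 2-[6-acetyl-5-(tert-butyldimethylsilyloxy)-1-benzofuran-2-yl]prop-2-enal | C=C(C=O)c1cc2cc(O[Si](C)(C)C(C)(C)C)c(C(C)=O)cc2o1
A9 | alternative 3 | (E)-3-[4-(tert-butyldimethylsilyloxy)-3-methoxyphenyl]prop-2-en-1-yl acetate | COc1cc(/C=C/COC(C)=O)ccc1O[Si](C)(C)C(C)(C)C
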